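**Plan**

- Retrosynthesis: the enone Cα=Cβ bond is cut first (aldol condensation of a ring A methyl ketone with a ring B aldehyde). Ring B is then cut at C1–C2 and C3–C4 (alkyne [4+2]), and the acyclic diene precursor at the bond between its ketone carbon and its oxygenated α-carbon (ester enolate acylation).
- Enabling feature: ring B (C1 2-methylbut-3-en-2-yl, C2 H, C3 propenone carbon, C4 OMe, C5 OH, C6 OH) has its three oxygens on the adjacent carbons C4, C5 and C6, bounded by the carbon-substituted C3 and C1. C4–C5–C6–C1 therefore corresponds to a 1,1,2,3-tetraoxygenated butadiene and C2–C3 to a propiolate.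
- Forward: the chain is joined by acylating the enolate of MOM-protected methyl glycolate with 3,3-dimethylpent-4-enoyl chloride. Enol ether formation and γ-enolization/silylation give the diene, and ring B, the only ring made, closes by cycloaddition with methyl propiolate and aromatizes.
- The salicylate is then O-methylated, taken to the aldehyde and condensed with MOM-protected 4'-hydroxyacetophenone (ring A is bought). All three MOM groups are removed in one acid step.
- Stereochemistry: the target has no stereocentre; the (E)-enone comes from the thermodynamically controlled dehydration in the aldol condensation.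

Key step: step 7

Remark: the geometry of the enol ether double bond in 10 and of the ketene acetal double bond in 11, 12 and 14 has no consequence, because these carbons end up in the aromatic ring; one isomer is drawn. Compounds 8, 14 and 21 are racemic.

**Route**

Step 1
Reactants: 1 methyl glycolate
Product: 2 methyl 2-(methoxymethoxy)acetate
Conditions: MOMCl, iPr2NEt, CH2Cl2, 0 °C to rt
Reagents that add atoms: chloromethyl methyl ether (MOMCl), COCCl
Why: O-alkylation of a primary alcohol by the oxocarbenium-like chloromethyl ether under amine base is a standard acetal (MOM) protection and leaves the ester untouched.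

Step 2
Reactants: 3 methyl 3,3-dimethylpent-4-enoate
Product: 5 3,3-dimethylpent-4-enoic acid, via lithium carboxylate 4 (not isolated)
Conditions: LiOH·H2O, THF/MeOH/H2O, rt; then 1 M HCl
Reagents that add atoms: lithium hydroxide (LiOH), [Li+].[OH-]
Why: Saponification of an unhindered methyl ester by acyl–oxygen cleavage, followed by acidification, should give the acid with the quaternary carbon and vinyl group unaffected.

Step 3
Reactants: 5 3,3-dimethylpent-4-enoic acid
Product: 6 3,3-dimethylpent-4-enoyl chloride
Conditions: (COCl)2, cat. DMF, CH2Cl2, 0 °C to rt; concentrate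
Reagents that add atoms: oxalyl chloride, O=C(Cl)C(=O)Cl
Why: DMF-catalysed acyl chloride formation proceeds through a chloroiminium activator under neutral, cold conditions that the isolated alkene tolerates.

Step 4
Reactants: 2 methyl 2-(methoxymethoxy)acetate; 6 3,3-dimethylpent-4-enoyl chloride
Product: 8 methyl 2-(methoxymethoxy)-5,5-dimethyl-3-oxohept-6-enoate, via lithium enolate 7 (not isolated)
Conditions: 2 (2.1 equiv), LiN(iPr)2 (LDA, 2.1 equiv), THF, −78 °C; then 6 (1.0 equiv), −78 °C; aq. NH4Cl
Reagents that add atoms: none
Why: Crossed Claisen condensation by C-acylation of a preformed, chelated lithium glycolate enolate with an acid chloride should be fast at −78 °C, the second equivalent of enolate deprotonating the more acidic β-keto ester and so preventing double acylation.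

Step 5
Reactants: 8 methyl 2-(methoxymethoxy)-5,5-dimethyl-3-oxohept-6-enoate
Product: 10 methyl (2E)-2,3-bis(methoxymethoxy)-5,5-dimethylhepta-2,6-dienoate, via sodium enolate 9 (not isolated)
Conditions: NaH, THF, 0 °C; then MOMCl, 0 °C to rt
Reagents that add atoms: chloromethyl methyl ether (MOMCl), COCCl
Why: O-alkylation of a β-keto ester enolate by a hard, oxocarbenium-like electrophile should give the enol ether, C-alkylation being disfavoured because it would create a quaternary carbon at the already oxygenated α-position.

Step 6
Reactants: 10 methyl (2E)-2,3-bis(methoxymethoxy)-5,5-dimethylhepta-2,6-dienoate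
Product: 12 trimethyl{[(1E,3Z)-1-methoxy-2,3-bis(methoxymethoxy)-5,5-dimethylhepta-1,3,6-trien-1-yl]oxy}silane, via lithium dienolate 11 (not isolated)
Conditions: LiN(iPr)2 (LDA), THF, −78 °C; then Me3SiCl, −78 °C to rt; pentane, filtration under argon, used crude
Reagents that add atoms: chlorotrimethylsilane, C[Si](C)(C)Cl
Why: Kinetic γ-deprotonation of a 3-alkoxy-2-enoate and O-silylation of the extended ester enolate is the standard preparation of 1,3-dialkoxy-1-silyloxybuta-1,3-dienes, and allylic 1,3-strain with the C2 substituent should place the quaternary group trans to C2 (3Z).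

Step 7
Reactants: 12 trimethyl{[(1E,3Z)-1-methoxy-2,3-bis(methoxymethoxy)-5,5-dimethylhepta-1,3,6-trien-1-yl]oxy}silane; 13 methyl propiolate
Product: 15 methyl 2-hydroxy-3,4-bis(methoxymethoxy)-5-(2-methylbut-3-en-2-yl)benzoate, via cyclohexadiene cycloadduct 14 (not isolated)
Conditions: 13 (2 equiv), PhMe, 90 °C, sealed tube; then SiO2, CH2Cl2, rt
Reagents that add atoms: none
Why: The electron-rich diene 12, whose HOMO is raised by four oxygen donors, should combine with the electron-poor alkyne 13 in a concerted but strongly asynchronous [4+2] cycloaddition: the diene terminus bearing the quaternary group bonds first to the unsubstituted β-carbon of the propiolate (ring bond C1–C2) and the ketene acetal carbon then closes onto the ester-bearing α-carbon (ring bond C3–C4). The closest known reaction type is the Diels–Alder benzannulation of 1-alkoxy-1-silyloxy-3-oxybuta-1,3-dienes with acetylenic esters, which gives salicylates and resorcylates. Ring B is closed as a six-membered carbocycle by this intermolecular cycloaddition, and cyclohexa-1,4-diene 14 aromatizes on SiO2 when its mixed methyl trimethylsilyl ketal collapses with loss of MeOSiMe3 and the resulting dienone tautomerizes by loss of the doubly allylic hydrogen. No stereocentre is created in 15, since the two sp3 carbons of 14 are transient. The selectivity needed is regiochemical and is secured by polarization (the two ketene acetal oxygens and the enol ether oxygen at diene C3 all push electron density to the terminus remote from the ketene acetal, only the oxygen at diene C2 opposes, and the propiolate LUMO is largest at its β-carbon) and by sterics (the tert-alkyl-bearing terminus can only meet the unsubstituted alkyne carbon). The 3Z geometry keeps the quaternary group on the outside of the s-cis diene, and the isolated vinyl group, being unactivated, should not compete.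

Step 8
Reactants: 15 methyl 2-hydroxy-3,4-bis(methoxymethoxy)-5-(2-methylbut-3-en-2-yl)benzoate
Product: 16 methyl 2-methoxy-3,4-bis(methoxymethoxy)-5-(2-methylbut-3-en-2-yl)benzoate
Conditions: MeI, K2CO3, DMF, 40 °C
Reagents that add atoms: iodomethane, CI
Why: Williamson methylation of the only free phenol, whose hydrogen bond to the ester is broken in DMF on deprotonation, should be clean because the other two oxygens are capped as non-migrating acetals.

Step 9
Reactants: 16 methyl 2-methoxy-3,4-bis(methoxymethoxy)-5-(2-methylbut-3-en-2-yl)benzoate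
Product: 17 [2-methoxy-3,4-bis(methoxymethoxy)-5-(2-methylbut-3-en-2-yl)phenyl]methanol
Conditions: iBu2AlH (2.5 equiv), CH2Cl2, −78 to 0 °C; aq. KNaC4H4O6 work-up
Reagents that add atoms: none
Why: Hydride reduction of an aryl ester to the benzylic alcohol by an aluminium hydride is routine and spares aryl MOM ethers and the terminal alkene at low temperature.

Step 10
Reactants: 17 [2-methoxy-3,4-bis(methoxymethoxy)-5-(2-methylbut-3-en-2-yl)phenyl]methanol
Product: 18 2-methoxy-3,4-bis(methoxymethoxy)-5-(2-methylbut-3-en-2-yl)benzaldehyde
Conditions: MnO2 (activated, excess), CH2Cl2, rt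
Reagents that add atoms: none
Why: Heterogeneous MnO2 oxidation is selective for benzylic alcohols, stops at the aldehyde and is neutral enough for the acetals.

Step 11
Reactants: 19 4'-hydroxyacetophenone
Product: 20 1-[4-(methoxymethoxy)phenyl]ethan-1-one
Conditions: MOMCl, iPr2NEt, CH2Cl2, 0 °C to rt
Reagents that add atoms: chloromethyl methyl ether (MOMCl), COCCl
Why: MOM protection of the phenol removes the acidic proton, which would otherwise give a phenoxide that lowers the acidity of the methyl ketone in the condensation.

Step 12
Reactants: 18 2-methoxy-3,4-bis(methoxymethoxy)-5-(2-methylbut-3-en-2-yl)benzaldehyde; 20 1-[4-(methoxymethoxy)phenyl]ethan-1-one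
Product: 22 (E)-3-[2-methoxy-3,4-bis(methoxymethoxy)-5-(2-methylbut-3-en-2-yl)phenyl]-1-[4-(methoxymethoxy)phenyl]prop-2-en-1-one, via aldol adduct 21 (not isolated)
Conditions: KOH, EtOH/H2O, rt
Reagents that add atoms: none
Why: Claisen–Schmidt condensation of a non-enolizable aryl aldehyde with a methyl ketone gives the aldol, whose E1cB dehydration under equilibrating conditions delivers the conjugated (E)-enone, the base-stable acetals keeping the para oxygen from becoming a deactivating phenoxide.

Step 13
Reactants: 22 (E)-3-[2-methoxy-3,4-bis(methoxymethoxy)-5-(2-methylbut-3-en-2-yl)phenyl]-1-[4-(methoxymethoxy)phenyl]prop-2-en-1-one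
Product: 23 (E)-3-[3,4-dihydroxy-2-methoxy-5-(2-methylbut-3-en-2-yl)phenyl]-1-(4-hydroxyphenyl)prop-2-en-1-one
Conditions: 3 M aq. HCl, MeOH, 45 °C, argon
Reagents that add atoms: none
Why: Acid-catalysed transacetalization of aryl MOM ethers to methanol is facile under mild protic acid, whereas the enone, the aryl methyl ether and the vinyl group (whose protonation would need a secondary cation beside a quaternary carbon) should persist, with the (E)-alkene remaining the thermodynamic isomer.

**Compound list**

1 | methyl glycolate | COC(=O)CO | starting material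
2 | methyl 2-(methoxymethoxy)acetate | COCOCC(=O)OC | intermediate
3 | methyl 3,3-dimethylpent-4-enoate | C=CC(C)(C)CC(=O)OC | starting material
4 | lithium 3,3-dimethylpent-4-enoate (not isolated) | C=CC(C)(C)CC(=O)[O-].[Li+] | intermediate
5 | 3,3-dimethylpent-4-enoic acid | C=CC(C)(C)CC(=O)O | intermediate
6 | 3,3-dimethylpent-4-enoyl chloride | C=CC(C)(C)CC(=O)Cl | intermediate
7 | lithium enolate of 2, enolate oxygen cis to the MOM oxygen (not isolated) | COCO/C=C(\[O-])OC.[Li+] | intermediate
8 | methyl 2-(methoxymethoxy)-5,5-dimethyl-3-oxohept-6-enoate (racemic) | C=CC(C)(C)CC(=O)C(OCOC)C(=O)OC | intermediate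
9 | sodium enolate of 8, enolate oxygen cis to the ester (not isolated) | C=CC(C)(C)C/C([O-])=C(\OCOC)C(=O)OC.[Na+] | intermediate
10 | methyl (2E)-2,3-bis(methoxymethoxy)-5,5-dimethylhepta-2,6-dienoate | C=CC(C)(C)C/C(OCOC)=C(\OCOC)C(=O)OC | intermediate
11 | lithium dienolate of 10, quaternary group trans to C2 across C3=C4 (not isolated) | CO/C([O-])=C(OCOC)/C(OCOC)=C/C(C)(C)C=C.[Li+] | intermediate
12 | trimethyl{[(1E,3Z)-1-methoxy-2,3-bis(methoxymethoxy)-5,5-dimethylhepta-1,3,6-trien-1-yl]oxy}silane | CO/C(O[Si](C)(C)C)=C(OCOC)/C(OCOC)=C/C(C)(C)C=C | intermediate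
13 | methyl propiolate | C#CC(=O)OC | starting material
14 | methyl 6-methoxy-4,5-bis(methoxymethoxy)-3-(2-methylbut-3-en-2-yl)-6-(trimethylsilyloxy)cyclohexa-1,4-diene-1-carboxylate, racemic, OMe cis to the side chain (not isolated) | COC(=O)C1=C[C@@H](C(C)(C)C=C)C(OCOC)=C(OCOC)[C@]1(OC)O[Si](C)(C)C | intermediate
15 | methyl 2-hydroxy-3,4-bis(methoxymethoxy)-5-(2-methylbut-3-en-2-yl)benzoate | C=CC(C)(C)c1cc(C(=O)OC)c(O)c(OCOC)c1OCOC | intermediate
16 | methyl 2-methoxy-3,4-bis(methoxymethoxy)-5-(2-methylbut-3-en-2-yl)benzoate | C=CC(C)(C)c1cc(C(=O)OC)c(OC)c(OCOC)c1OCOC | intermediate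
17 | [2-methoxy-3,4-bis(methoxymethoxy)-5-(2-methylbut-3-en-2-yl)phenyl]methanol | C=CC(C)(C)c1cc(CO)c(OC)c(OCOC)c1OCOC | intermediate
18 | 2-methoxy-3,4-bis(methoxymethoxy)-5-(2-methylbut-3-en-2-yl)benzaldehyde | C=CC(C)(C)c1cc(C=O)c(OC)c(OCOC)c1OCOC | intermediate
19 | 4'-hydroxyacetophenone | CC(=O)c1ccc(O)cc1 | starting material
20 | 1-[4-(methoxymethoxy)phenyl]ethan-1-one | CC(=O)c1ccc(OCOC)cc1 | intermediate
21 | 3-hydroxy-3-[2-methoxy-3,4-bis(methoxymethoxy)-5-(2-methylbut-3-en-2-yl)phenyl]-1-[4-(methoxymethoxy)phenyl]propan-1-one, racemic (not isolated) | C=CC(C)(C)c1cc(C(O)CC(=O)c2ccc(OCOC)cc2)c(OC)c(OCOC)c1OCOC | intermediate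
22 | (E)-3-[2-methoxy-3,4-bis(methoxymethoxy)-5-(2-methylbut-3-en-2-yl)phenyl]-1-[4-(methoxymethoxy)phenyl]prop-2-en-1-one | C=CC(C)(C)c1cc(/C=C/C(=O)c2ccc(OCOC)cc2)c(OC)c(OCOC)c1OCOC | intermediate
23 | (E)-3-[3,4-dihydroxy-2-methoxy-5-(2-methylbut-3-en-2-yl)phenyl]-1-(4-hydroxyphenyl)prop-2-en-1-one | C=CC(C)(C)c1cc(/C=C/C(=O)c2ccc(O)cc2)c(OC)c(O)c1O | target

**Step count**

Total: 13 steps. Longest linear sequence: 11 steps (from 3 through steps 2–10, 12 and 13).

**Steps most likely to fail**

Step 7. Bond formation at the tert-alkyl-substituted diene terminus may be so slow that thermal desilylation or oligomerization of the ketene acetal outruns ring closure. The fallback sets out from 12 and replaces the alkyne with methyl 2-bromoacrylate, a more reactive alkene dienophile of the same polarization that should react in CH2Cl2 at 0 °C to rt. This would give methyl 1-bromo-2-methoxy-3,4-bis(methoxymethoxy)-5-(2-methylbut-3-en-2-yl)-2-(trimethylsilyloxy)cyclohex-3-ene-1-carboxylate F1 as a diastereomer mixture. On SiO2 its silyl ketal should collapse to methyl 1-bromo-3,4-bis(methoxymethoxy)-5-(2-methylbut-3-en-2-yl)-2-oxocyclohex-3-ene-1-carboxylate F2. Dehydrobromination of F2 with DBU and tautomerization of the resulting dienone would return to the route at 15.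

Step 6. Deprotonation at the methylene next to the quaternary carbon may be sluggish, letting the amide base attack the ester, or may give C-silylation or the wrong C3=C4 geometry. The fallback sets out from 8 and performs both enolizations under soft conditions (Me3SiOTf, Et3N, Et2O, 0 °C to rt), which should give (1E,3Z)-1-methoxy-2-(methoxymethoxy)-5,5-dimethyl-1,3-bis(trimethylsilyloxy)hepta-1,3,6-triene F3. Cycloaddition of F3 with 13 in toluene would give methyl 6-methoxy-5-(methoxymethoxy)-3-(2-methylbut-3-en-2-yl)-4,6-bis(trimethylsilyloxy)cyclohexa-1,4-diene-1-carboxylate F4. Aqueous acidic work-up would aromatize and desilylate it to methyl 2,4-dihydroxy-3-(methoxymethoxy)-5-(2-methylbut-3-en-2-yl)benzoate F5. Selective MOM protection of the non-chelated hydroxyl para to the ester (MOMCl, iPr2NEt, CH2Cl2, 0 °C) would rejoin the route at 15.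

Step 13. Protic acid may add the C6 phenol across the neighbouring vinyl group, or the air-sensitive catechol may degrade, before all three acetals are cleaved. The fallback sets out from 22 and avoids protic acid: Me3SiOTf and 2,2'-bipyridyl in MeCN at 0 °C should exchange the aryl MOM ethers for silyl ethers, the methoxymethyl cation being trapped by the bipyridyl. This would give (E)-3-[2-methoxy-5-(2-methylbut-3-en-2-yl)-3,4-bis(trimethylsilyloxy)phenyl]-1-[4-(trimethylsilyloxy)phenyl]prop-2-en-1-one F6, which water hydrolyses at neutral pH on work-up to 23.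

**Further compounds**

F1 | step 7 | methyl 1-bromo-2-methoxy-3,4-bis(methoxymethoxy)-5-(2-methylbut-3-en-2-yl)-2-(trimethylsilyloxy)cyclohex-3-ene-1-carboxylate (diastereomer mixture) | COC(=O)C1(Br)CC(C(C)(C)C=C)C(OCOC)=C(OCOC)C1(OC)O[Si](C)(C)C
F2 | step 7 | methyl 1-bromo-3,4-bis(methoxymethoxy)-5-(2-methylbut-3-en-2-yl)-2-oxocyclohex-3-ene-1-carboxylate (diastereomer mixture) | COC(=O)C1(Br)CC(C(C)(C)C=C)C(OCOC)=C(OCOC)C1=O
F3 | step 6 | (1E,3Z)-1-methoxy-2-(methoxymethoxy)-5,5-dimethyl-1,3-bis(trimethylsilyloxy)hepta-1,3,6-triene | CO/C(O[Si](C)(C)C)=C(OCOC)/C(O[Si](C)(C)C)=C/C(C)(C)C=C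
F4 | step 6 | methyl 6-methoxy-5-(methoxymethoxy)-3-(2-methylbut-3-en-2-yl)-4,6-bis(trimethylsilyloxy)cyclohexa-1,4-diene-1-carboxylate (racemic) | COC(=O)C1=CC(C(C)(C)C=C)C(O[Si](C)(C)C)=C(OCOC)C1(OC)O[Si](C)(C)C
F5 | step 6 | methyl 2,4-dihydroxy-3-(methoxymethoxy)-5-(2-methylbut-3-en-2-yl)benzoate | C=CC(C)(C)c1cc(C(=O)OC)c(O)c(OCOC)c1O
F6 | step 13 | (E)-3-[2-methoxy-5-(2-methylbut-3-en-2-yl)-3,4-bis(trimethylsilyloxy)phenyl]-1-[4-(trimethylsilyloxy)phenyl]prop-2-en-1-one | C=CC(C)(C)c1cc(/C=C/C(=O)c2ccc(O[Si](C)(C)C)cc2)c(OC)c(O[Si](C)(C)C)c1O[Si](C)(C)C
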